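## Retrosynthetic overview
1. The last bond made is C13–C14. An unmasked isovaleryl anion (acylzirconocene from isobutene and CO) is coupled with the π-allyl-Pd of a primary allylic acetate, so the base-sensitive β,γ-enone is formed in the final operation.
2. The key bond is C1–C2. The carbonyl carbon of 3-furaldehyde is converted catalytically into a chiral α-silyloxy carbanion (Cu–Si addition, then [1,2]-Brook shift). This couples with the π-allyl-Pd of a farnesyl-type carbonate, setting C1 (S) and giving the linear isomer that ordinary allyl-metal addition does not give.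
3. The C15 linker comes from (2E,6E)-farnesol by O-Boc formation, terminal SeO2 (E)-hydroxylation and O-TBS protection. Two E-alkenes are bought; the third is set by the oxidation.
4. No ring is formed. The furan arrives intact with 3-furaldehyde.

The enantiomer of the chiral NHC–Cu catalyst is chosen to deliver 1S with 3-furaldehyde. The facial sense is checked once by Mosher analysis of the derived alcohol, and both ligand antipodes are equally available.

## Route

**Step 1**
Reactants: 1 (2E,6E)-farnesol
Product: 2 tert-butyl (2E,6E)-3,7,11-trimethyldodeca-2,6,10-trien-1-yl carbonate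
Conditions: Boc2O (1.3 equiv), DMAP (10 mol %), CH2Cl2, 0 °C → rt
Reagents that add atoms: di-tert-butyl dicarbonate, CC(C)(C)OC(=O)OC(=O)OC(C)(C)C
Why: DMAP-catalysed O-acylation of an unhindered primary allylic alcohol gives the mixed carbonate, which later ionises to π-allyl-Pd and releases the t-BuO⁻ that turns over copper.

**Step 2**
Reactants: 2 farnesyl tert-butyl carbonate
Product: 3 tert-butyl (2E,6E,10E)-12-hydroxy-3,7,11-trimethyldodeca-2,6,10-trien-1-yl carbonate
Conditions: SeO2 (10 mol %), salicylic acid (10 mol %), t-BuOOH (3.5 equiv), CH2Cl2, 0 °C → rt, stopped at about 70 % conversion (2 recovered)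
Reagents that add atoms: tert-butyl hydroperoxide, CC(C)(C)OO (terminal oxidant; its O is delivered through catalytic SeO2, O=[Se]=O)
Why: Catalytic SeO2/TBHP allylic oxidation (ene reaction, then [2,3]-sigmatropic shift) attacks the least hindered, most electron-rich terminal isopropylidene at its E-methyl group and gives only the 10E alcohol, while the C2 alkene is deactivated by the allylic carbonate.

**Step 3**
Reactants: 3 12-hydroxy carbonate
Product: 4 tert-butyl (2E,6E,10E)-12-[(tert-butyldimethylsilyl)oxy]-3,7,11-trimethyldodeca-2,6,10-trien-1-yl carbonate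
Conditions: TBSCl (1.2 equiv), imidazole (2 equiv), CH2Cl2, 0 °C → rt
Reagents that add atoms: tert-butyldimethylsilyl chloride, CC(C)(C)[Si](C)(C)Cl
Why: Standard imidazole-promoted silylation removes the only acidic proton (it would protonate the organocopper of step 4) and leaves a group that Pd(0) does not ionise.

**Step 4 (key step)**
Reactants: 4 TBS-protected carbonate; 5 furan-3-carbaldehyde
Product: 7 (1S,3E,7E,11E)-13-[(tert-butyldimethylsilyl)oxy]-1-[(dimethylphenylsilyl)oxy]-1-(furan-3-yl)-4,8,12-trimethyltrideca-3,7,11-triene, via α-silyloxy(3-furyl)methylcopper 6 (not isolated)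
Conditions: 5 (1.5 equiv), PhMe2Si–Bpin (1.5 equiv), L*CuCl (10 mol %; L* = C2-symmetric trans-1,3-bis(2-isopropylphenyl)-4,5-diphenylimidazolidin-2-ylidene, used as whichever enantiomer delivers (1S)-7), KOt-Bu (12 mol %), Pd2(dba)3 (2.5 mol %), dppf (6 mol %), toluene, 30 °C
Reagents that add atoms: (dimethylphenylsilyl)boronic acid pinacol ester, C[Si](C)(c1ccccc1)B1OC(C)(C)C(C)(C)O1
Why: Proposed new method: L*Cu–SiMe2Ph adds to one face of the aldehyde, the α-silyl copper alkoxide undergoes a [1,2]-Brook rearrangement to the configurationally defined α-silyloxy organocopper 6 (an aldehyde-derived α-alkoxy carbanion), and 6 transmetalates stereospecifically to the π-allyl-Pd(dppf) formed from 4, with reductive elimination at the unhindered CH2 terminus giving the linear 3E product and setting C1 as S under ligand control; the closest known reaction type is the synergistic chiral NHC–Cu/Pd–bisphosphine three-component coupling of aromatic aldehydes, silylboronates and aryl or simple allyl electrophiles, and what is new here is the 3-furyl aldehyde and the trisubstituted farnesyl-type carbonate.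

**Step 5**
Reactants: 7 bis-silyl ether
Product: 9 (1S,3E,7E,11E)-1-(furan-3-yl)-4,8,12-trimethyltrideca-3,7,11-triene-1,13-diyl diacetate, via diol 8 (not isolated)
Conditions: TBAF (2.2 equiv), THF, 0 °C → rt; then Ac2O (5 equiv), DMAP (10 mol %), 0 °C → rt, one pot
Reagents that add atoms: acetic anhydride, CC(=O)OC(C)=O
Why: Fluoride desilylation breaks only Si–O bonds, so C1 stays S, and in-pot DMAP-catalysed acetylation installs the final C1 acetate together with the primary allylic acetate leaving group needed for step 6.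

**Step 6**
Reactants: 9 diacetate; 10 isobutene
Product: 13 (1S,3E,7E,11E)-1-(furan-3-yl)-4,8,12,16-tetramethyl-14-oxoheptadeca-3,7,11-trien-1-yl acetate (target), via isobutylzirconocene chloride 11 (not isolated), via isovalerylzirconocene chloride 12 (not isolated)
Conditions: Cp2Zr(H)Cl (2 equiv), 10 (excess), CH2Cl2, rt; CO (1 atm), rt, 2 h; Ar purge; then 9 (1 equiv), PdCl2(PPh3)2 (5 mol %), toluene, rt → 40 °C
Reagents that add atoms: carbon monoxide, [C-]#[O+]; zirconocene chloride hydride, [H][Zr](Cl)(C1C=CC=C1)C1C=CC=C1 (its Cp2ZrCl unit is carried only in 11 and 12; it leaves only H in 13)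
Why: Hydrozirconation and CO insertion give acylzirconocene 12, an unmasked isovaleryl anion donor that transmetalates to the π-allyl-Pd formed only from the primary allylic acetate (the C1 acetate is homoallylic and is not ionised), and acyl–allyl reductive elimination at the CH2 terminus of the syn-π-allyl gives the 11E β,γ-enone under neutral conditions that leave C1 untouched (Pd-catalysed allylic acylation with an acylzirconocene).

## Compound list
1 | (2E,6E)-farnesol | OC/C=C(\C)CC/C=C(\C)CCC=C(C)C | starting material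
2 | tert-butyl (2E,6E)-farnesyl carbonate | CC(C)(C)OC(=O)OC/C=C(\C)CC/C=C(\C)CCC=C(C)C | intermediate
3 | tert-butyl (2E,6E,10E)-12-hydroxyfarnesyl carbonate | CC(C)(C)OC(=O)OC/C=C(\C)CC/C=C(\C)CC/C=C(\C)CO | intermediate
4 | tert-butyl (2E,6E,10E)-12-(TBS-oxy)farnesyl carbonate | CC(C)(C)OC(=O)OC/C=C(\C)CC/C=C(\C)CC/C=C(\C)CO[Si](C)(C)C(C)(C)C | intermediate
5 | furan-3-carbaldehyde | O=Cc1ccoc1 | starting material
6 | (S)-[(dimethylphenylsilyloxy)(furan-3-yl)methyl]copper(I)·L* (NHC ligand omitted from SMILES; drawn for stereoretentive Cu→Pd transfer) | C[Si](C)(c1ccccc1)O[C@@H]([Cu])c1ccoc1 | intermediate (not isolated)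
7 | (1S,3E,7E,11E)-13-(TBS-oxy)-1-(dimethylphenylsilyloxy)-1-(furan-3-yl)-4,8,12-trimethyltrideca-3,7,11-triene | C[Si](C)(c1ccccc1)O[C@@H](C/C=C(\C)CC/C=C(\C)CC/C=C(\C)CO[Si](C)(C)C(C)(C)C)c1ccoc1 | intermediate
8 | (1S,3E,7E,11E)-1-(furan-3-yl)-4,8,12-trimethyltrideca-3,7,11-triene-1,13-diol | O[C@@H](C/C=C(\C)CC/C=C(\C)CC/C=C(\C)CO)c1ccoc1 | intermediate (not isolated)
9 | (1S,3E,7E,11E)-1-(furan-3-yl)-4,8,12-trimethyltrideca-3,7,11-triene-1,13-diyl diacetate | CC(=O)O[C@@H](C/C=C(\C)CC/C=C(\C)CC/C=C(\C)COC(C)=O)c1ccoc1 | intermediate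
10 | isobutene | C=C(C)C | starting material
11 | isobutylzirconocene chloride (Cp drawn η1) | CC(C)C[Zr](Cl)(C1C=CC=C1)C1C=CC=C1 | intermediate (not isolated)
12 | isovalerylzirconocene chloride (Cp drawn η1) | CC(C)CC(=O)[Zr](Cl)(C1C=CC=C1)C1C=CC=C1 | intermediate (not isolated)
13 | (1S,3E,7E,11E)-1-(furan-3-yl)-4,8,12,16-tetramethyl-14-oxoheptadeca-3,7,11-trien-1-yl acetate | CC(=O)O[C@@H](C/C=C(\C)CC/C=C(\C)CC/C=C(\C)CC(=O)CC(C)C)c1ccoc1 | target

## Step count and risks
Total steps: 6. Longest linear sequence: 6 (from 1).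

**Step 4 (highest risk).**
- The π-rich 3-furyl group may slow the Brook shift.
- The π-allyl-Pd may eliminate to farnesene-type dienes, or lose 3E purity, before transmetalation.
- The ee on this aldehyde is untested.

Fallback, setting out from 4 and 5: make the same C1–C2 bond at the ketone oxidation level and set the stereocentre afterwards by reduction. Cooperative thiazolium-derived NHC/Pd(0)–bisphosphine catalysis couples the Breslow acyl anion of 5 with the π-allyl-Pd from 4. This gives (3E,7E,11E)-13-[(tert-butyldimethylsilyl)oxy]-1-(furan-3-yl)-4,8,12-trimethyltrideca-3,7,11-trien-1-one F1. Reduction with (R)-Me-CBS and catecholborane in toluene at −78 °C (furyl as the large group, non-basic medium) gives (1S,3E,7E,11E)-13-[(tert-butyldimethylsilyl)oxy]-1-(furan-3-yl)-4,8,12-trimethyltrideca-3,7,11-trien-1-ol F2. The TBAF treatment of step 5 converts this to diol 8, where the route is rejoined.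

**Step 6.**
- The allylic acetate may transmetalate sluggishly.
- Pd–H or Lewis-acidic Zr species may move the alkene into conjugation.

Fallback, setting out from 9: replace the acyl-metal by a soft, masked acyl anion. Tsuji–Trost allylation of excess 3-methyl-1-nitrobutane with 9 (Pd(PPh3)4, Cs2CO3, THF/DMSO) gives (1S,3E,7E,11E)-1-(furan-3-yl)-4,8,12,16-tetramethyl-14-nitroheptadeca-3,7,11-trien-1-yl acetate F3 as C14 epimers. The nitronate is then formed with exactly 1 equiv NaOMe at 0 °C. A buffered McMurry–Nef reaction (TiCl3, NH4OAc, pH 5–6) gives the ketone without base-induced conjugation, rejoining at 13.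

**Step 2.**
- Conversion and regioselectivity are moderate.
- Over-oxidation to the enal competes.

Fallback, setting out from 2: degrade and rebuild the terminus.
- Terminal-selective bromohydrin formation (NBS, THF/H2O, 0 °C) gives tert-butyl (2E,6E)-10-bromo-11-hydroxy-3,7,11-trimethyldodeca-2,6-dien-1-yl carbonate F4.
- DBU closes it to tert-butyl (2E,6E)-9-(3,3-dimethyloxiran-2-yl)-3,7-dimethylnona-2,6-dien-1-yl carbonate F5.
- H5IO6 (THF/H2O, 0 °C) cleaves it to tert-butyl (2E,6E)-3,7-dimethyl-10-oxodeca-2,6-dien-1-yl carbonate F6.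
- E-selective Wittig reaction with Ph3P=C(CH3)CHO (toluene, 80 °C) gives tert-butyl (2E,6E,10E)-3,7,11-trimethyl-12-oxododeca-2,6,10-trien-1-yl carbonate F7.
- Luche reduction (NaBH4, CeCl3, MeOH, 0 °C) rejoins the route at 3.

## Further compounds
F1 | step 4 | (3E,7E,11E)-13-[(tert-butyldimethylsilyl)oxy]-1-(furan-3-yl)-4,8,12-trimethyltrideca-3,7,11-trien-1-one | O=C(C/C=C(\C)CC/C=C(\C)CC/C=C(\C)CO[Si](C)(C)C(C)(C)C)c1ccoc1
F2 | step 4 | (1S,3E,7E,11E)-13-[(tert-butyldimethylsilyl)oxy]-1-(furan-3-yl)-4,8,12-trimethyltrideca-3,7,11-trien-1-ol | O[C@@H](C/C=C(\C)CC/C=C(\C)CC/C=C(\C)CO[Si](C)(C)C(C)(C)C)c1ccoc1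
F3 | step 6 | (1S,3E,7E,11E)-1-(furan-3-yl)-4,8,12,16-tetramethyl-14-nitroheptadeca-3,7,11-trien-1-yl acetate (C14 epimers) | CC(=O)O[C@@H](C/C=C(\C)CC/C=C(\C)CC/C=C(\C)CC(CC(C)C)[N+](=O)[O-])c1ccoc1
F4 | step 2 | tert-butyl (2E,6E)-10-bromo-11-hydroxy-3,7,11-trimethyldodeca-2,6-dien-1-yl carbonate (racemic) | CC(C)(C)OC(=O)OC/C=C(\C)CC/C=C(\C)CCC(Br)C(C)(C)O
F5 | step 2 | tert-butyl (2E,6E)-9-(3,3-dimethyloxiran-2-yl)-3,7-dimethylnona-2,6-dien-1-yl carbonate (racemic) | CC(C)(C)OC(=O)OC/C=C(\C)CC/C=C(\C)CCC1OC1(C)C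
F6 | step 2 | tert-butyl (2E,6E)-3,7-dimethyl-10-oxodeca-2,6-dien-1-yl carbonate | CC(C)(C)OC(=O)OC/C=C(\C)CC/C=C(\C)CCC=O
F7 | step 2 | tert-butyl (2E,6E,10E)-3,7,11-trimethyl-12-oxododeca-2,6,10-trien-1-yl carbonate | CC(C)(C)OC(=O)OC/C=C(\C)CC/C=C(\C)CC/C=C(\C)C=O
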